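At early times, with neither charge yet touched, your question about these flasks looked to me like a fork at catalyst intermediate A, so I started there for your quick number.

| flask | substrate | reagent | capture agent | free catalyst | time |
|---|---|---|---|---|---|
| south-west | 0.50 M | 0.900 M | 0.0500 M | 0.50 mM | 4.0 min |
| south-east | 0.50 M | 0.900 M | 0.0500 M | 1.5 mM | 4.0 min |
| north-west | 0.50 M | 0.900 M | 0.0500 M | 4.5 mM | 4.0 min |

- which of these there is most of at the end, counted by the substrate in it, south-west (catalyst intermediate A / substrate / trapped intermediate / product / catalyst intermediate B)
- which of these there is most of at the end, counted by the substrate in it, south-east (catalyst intermediate A / substrate / trapped intermediate / product / catalyst intermediate B)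
- which of these there is most of at the end, counted by the substrate in it, north-west (catalyst intermediate A / substrate / trapped intermediate / product / catalyst intermediate B)
- how much there is at the end of the one of these that leads, in percent of the substrate charged: south-west
- how much there is at the end of the one of these that leads, in percent of the substrate charged: south-east
- how much there is at the end of the one of these that leads, in percent of the substrate charged: north-west

    substrate + free catalyst → catalyst intermediate A (k1 = 3900 M⁻¹ s⁻¹)
    reagent + catalyst intermediate A ⇌ catalyst intermediate B (K2 = 94.4 M⁻¹, k2 = 1600 M⁻¹ s⁻¹)
    catalyst intermediate B → free catalyst + product (k3 = 54.9 s⁻¹)
    catalyst intermediate A + capture agent → trapped intermediate (k4 = 237 M⁻¹ s⁻¹)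

Reagent and capture agent each take catalyst intermediate A at a rate proportional to their own amount, and catalyst intermediate B went forward on 76.4% of its visits, since its forward constant of 54.9 s⁻¹ is larger than its return of 16.9 s⁻¹. The ratio of the two rate constants at the fork, times that share, gave 5.16. I called this the fork ratio, a selectivity factor: the fractional use of reagent into product over the fractional use of capture agent. One is the zero of this scale, the even fork, where both charges shrink by the same fraction; in general the fraction of reagent left is the fraction of capture agent left raised to this power.

At the start that meant 92.9 product per trapped catalyst, the turnover number, or about 1.69 s at the pace of the last step, short against 4.0 min. So I dropped the clock and let each catalyst take one capture agent. South-west then kept 0.990 of its capture agent and 0.949 of its reagent, south-east 0.970 and 0.855, north-west 0.910 and 0.615. Spent reagent is product, so I committed to substrate leading in south-west at 90.8%, substrate in south-east at 73.5%, and product in north-west at 69.3%.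

The forecast named substrate, substrate and product, at 90.7%, 73.3% and 69.9%, which differ from mine in the first decimal, on the ground that the product is “set by the catalyst charge times that turnover number rather than by time”.

The flasks ended with substrate leading at 90.8% in south-west, substrate at 73.5% in south-east, and product at 69.3% in north-west.

In south-east the last step had half its turnover behind it by 1.18 s, and by 2.00 min the catalyst stood as trapped intermediate, 100% of its charge, with 97% of the capture agent left and 85% of the reagent, the first raised to the fork ratio being 85.5%. In the further flask, like south-east but with 0.013 M of capture agent, the same power gave 53.1% of the reagent left and product at 84.4%, and that flask stood at 53.1% of its reagent and 84.4% product.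

The constants belong to no real substance; no experiment stands behind them.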